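I began with time, sorting the steps of these flasks by how long each takes.

    partner + free catalyst ⇌ catalyst intermediate A (K1 = 18.0 M⁻¹, k1 = 34.4 M⁻¹ s⁻¹)
    free catalyst + free catalyst ⇌ resting dimer (K2 = 11000 M⁻¹, k2 = 172 M⁻¹ s⁻¹)
    catalyst intermediate B → free catalyst + product (k3 = 4.37 s⁻¹)
    substrate + catalyst intermediate A → catalyst intermediate B (k4 = 38.2 M⁻¹ s⁻¹)

all flasks: substrate 0.10 M; partner 0.0900 M; time 20 s

| run | free catalyst |
|---|---|
| ash | 5.4 mM |
| alder | 8.1 mM |
| larch | 3.6 mM |

1. which of these there is most of at the end, counted by the substrate in it, ash (substrate / catalyst intermediate B / product)
2. which of these there is most of at the end, counted by the substrate in it, alder (substrate / catalyst intermediate B / product)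
3. which of these there is most of at the end, counted by the substrate in it, larch (substrate / catalyst intermediate B / product)
4. amount of the one of these that there is most of at the end, in percent of the substrate charged, ash
5. amount of the one of these that there is most of at the end, in percent of the substrate charged, alder
6. amount of the one of these that there is most of at the end, in percent of the substrate charged, larch

Catalyst intermediate A lasted 0.174 s and catalyst intermediate B 0.229 s, both far shorter than the run. So I treated them as balanced.

The dimer came next. With the charge of ash counted as dimer, the dimer balance left [free catalyst] at 0.495 mM, or 9.17% of the charge. The resting dimer was therefore the resting state. Close to that level, I reckoned a relaxation time constant of about 2.93 s, longer than the intermediates lasted but shorter than the run. This is a time constant near balance, not the time of arrival from the charge.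

Before that, the flask ran a burst. At the start of ash, 1.7 free catalyst went to catalyst intermediate A for each one going to the dimer. Counting one product per pass, I got a burst of 9.00 mM. The catalyst charge cancels in this rough reckoning, so I carried the same burst into my estimates for alder and larch, as a simplification and not as a statement about those flasks.

Then came the plateau. A share 66.7% of catalyst intermediate A went on with substrate at the charges, so ash started its plateau at 1.02 mM s⁻¹. That rate falls as substrate and partner fall, so I replaced the curve by its mean. The first guess of conversion was 29.4 mM, and I took half of it off both charges. This gave 0.809 mM s⁻¹. This is the mean plateau rate, the turnover with free catalyst at its dimer level and substrate and partner at mid-run amounts.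

Burst plus plateau left 74.8% of the substrate in ash. The same steps gave alder 0.950 mM s⁻¹ and 72.0% left. They gave larch 0.682 mM s⁻¹ and 77.4% left. I committed to substrate as the largest pool in each.

The forecast also named substrate and gave 75%, 71% and 80%, on the ground that "catalyst falls quickly into the resting dimer"; for larch it stood above mine.

The flasks held 74.2%, 70.2% and 78.0% of substrate in ash, alder and larch, ahead of product in each. In ash, product went from 18.2% at 10.0 s to 25.7% at 20.0 s. That is 0.753 mM s⁻¹, beside my mean plateau rate of 0.809 mM s⁻¹.

A neighbour of ash with 0.22 M of partner changes both terms. The burst became 22.0 mM, the first guess 72.0 mM, and the mean plateau rate 1.76 mM s⁻¹. So I expected 42.8% of substrate left. That neighbour held 43.6% substrate and 56.1% product.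

The constants used here are assumed; no experiment stands behind them.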